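**Retrosynthetic overview** (isochromene numbering: C1, O2, C3, C4, C4a, C5–C8, C8a)
1. Target ⇒ acid-labile protected precursor ⇒ orsellinoyl chloride + C7 tertiary alcohol of the azaphilone; the acrylate comes from a Wittig reaction on a C3 aldehyde.
2. Ring B (pyran) is formed last, by 6-endo cycloisomerisation (O2–C3) of an alkynyl 2-formyl-dienone ("vinylogous acid").
3. Ring A is formed first, in one operation: light opens a 4-alkynyl-2-pyranone to a (Z)-ketene that is captured by the lactate-derived dioxolanone enolate (C6–C7), followed by Dieckmann closure (C8–C8a).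
4. C7 comes from (S)-lactic acid: the pivaldehyde acetal relays its configuration and the acyl group enters anti to t-Bu, giving 7R.
5. Ring order: A, then B; side chain and orsellinate are attached afterwards.

Assumption: 4-bromo-2H-pyran-2-one is taken as a purchasable catalogue building block; its availability was not verified.

**Step 1**
Reactants: 1 (S)-lactic acid; 2 pivaldehyde
Product: 3 (2S,5S)-2-tert-butyl-5-methyl-1,3-dioxolan-4-one (cis)
Conditions: TsOH·H2O (cat.), H2SO4 (cat.), pentane, reflux, Dean–Stark; recrystallise from pentane at −78 °C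
Reagents that add atoms: none
Why: Acid-catalysed acetalisation under thermodynamic control (Seebach self-regeneration of stereocentres); the lactate centre sets the new acetal centre cis, and crystallisation upgrades the ratio.

**Step 2**
Reactants: 4 4-bromo-2H-pyran-2-one; 5 3,3-diethoxyprop-1-yne
Product: 6 4-(3,3-diethoxyprop-1-yn-1-yl)-2H-pyran-2-one
Conditions: PdCl2(PPh3)2 (2 mol %), CuI (4 mol %), Et3N, THF, rt
Reagents that add atoms: none
Why: Sonogashira coupling of a vinylogous acyl bromide, as practised on 4-bromo-6-methyl-2-pyranone; the acetal masks the side-chain aldehyde and contains no photo-isomerisable alkene.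

**Step 3**
Reactants: 3 (2S,5S)-2-tert-butyl-5-methyl-1,3-dioxolan-4-one; 6 4-(3,3-diethoxyprop-1-yn-1-yl)-2H-pyran-2-one
Product: 7 (5R)-2-(3,3-diethoxyprop-1-yn-1-yl)-4,5-dihydroxy-5-methyl-6-oxocyclohexa-1,3-diene-1-carbaldehyde (one tautomer of the "vinylogous acid"; C5 here = C7 of the target)
Conditions: 3 (1.3 equiv), LiTMP, THF, −78 °C; merge with 6 in THF through a T-mixer into an FEP flow coil, 310 nm LED, −90 °C, residence ca. 1 min; then dark, warm to 0 °C → rt, 1 h; AcOH quench
Reagents that add atoms: none (pivaldehyde is expelled)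
Why: Proposed new method: UV excitation of 6 triggers the known electrocyclic ring-opening of 2-pyranones to a (Z)-ketene-aldehyde, whose sp carbon is intercepted by the lithium enolate of 3 anti to t-Bu (C6–C7 bond, net retention of the lactate configuration = 7R), overriding the dark preference of carbanions for C6 (1,6-addition) of pyranones, and the resulting open-chain oxido-dienone anion, once out of the light, closes through C8a onto the dioxolanone carbonyl (6-enolendo-exo-trig Dieckmann/Claisen), releasing pivaldehyde and the C7–OH; untrapped ketene simply reverts to 6; closest known reactions are photolysis of 2-pyranones in methanol (ketene trapped as ester), C-acylation of ester enolates by ketenes, and Seebach enolate alkylation/acylation.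

**Step 4**
Reactants: 7 the vinylogous acid from Step 3
Product: 8 (7R)-7-hydroxy-7-methyl-6,8-dioxo-7,8-dihydro-6H-isochromene-3-carbaldehyde
Conditions: CuI (10 mol %), i-Pr2NEt, CH2Cl2, rt, dark; then 2 M aq. HCl, THF, rt → 40 °C
Reagents that add atoms: water, O (aldehyde oxygen)
Why: Cu(I)-promoted 6-endo-dig oxa-cyclisation of the formyl-enol oxygen onto the alkyne carbon δ to the ring ketone (the cycloisomerisation used in known azaphilone syntheses), then acetal hydrolysis on the acid-stable azaphilone; C7 has no α-hydrogen and is untouched.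

**Step 5**
Reactants: 8 the azaphilone aldehyde; 9 tert-butyl (triphenylphosphoranylidene)acetate
Product: 10 tert-butyl (2E)-3-[(7R)-7-hydroxy-7-methyl-6,8-dioxo-7,8-dihydro-6H-isochromen-3-yl]prop-2-enoate
Conditions: CH2Cl2, rt, dark
Reagents that add atoms: none
Why: Wittig olefination with a stabilised, weakly basic ylide gives the E-acrylate and tolerates the free tertiary alcohol.

**Step 6**
Reactants: 11 orsellinic acid (2,4-dihydroxy-6-methylbenzoic acid)
Product: 12 2,4-bis[(4-methoxybenzyl)oxy]-6-methylbenzoic acid
Conditions: PMBCl (3.3 equiv), K2CO3, DMF, 60 °C; then KOH, DMSO/H2O, 90 °C; acidify to pH 3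
Reagents that add atoms: 4-methoxybenzyl chloride, COc1ccc(CCl)cc1
Why: Williamson O-alkylation of both phenols and the carboxylate, then saponification of the PMB ester; PMB ethers are base-stable and, unlike MOM ethers, cannot cyclise onto the acid chloride made in Step 7.

**Step 7**
Reactants: 10 the azaphilone alcohol; 12 the bis-PMB orsellinic acid
Product: 13 (7R)-3-[(1E)-3-tert-butoxy-3-oxoprop-1-en-1-yl]-7-methyl-6,8-dioxo-7,8-dihydro-6H-isochromen-7-yl 2,4-bis[(4-methoxybenzyl)oxy]-6-methylbenzoate
Conditions: 12, 1-chloro-N,N,2-trimethylprop-1-en-1-amine (Ghosez reagent), CH2Cl2, 0 °C → rt; then 10, DMAP, Et3N, CH2Cl2, rt → 35 °C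
Reagents that add atoms: none
Why: Neutral acid-chloride formation followed by DMAP-catalysed O-acylation of the tertiary alcohol, the way 7-hydroxy-azaphilones are usually esterified; no bond to C7 is broken.

**Step 8**
Reactants: 13 the protected ester
Product: 14 mitorubrinic acid
Conditions: TFA/CH2Cl2 (1:2), anisole (10 equiv), 0 °C → rt
Reagents that add atoms: none
Why: Acidolysis removes the tert-butyl ester and both PMB ethers (anisole scavenges the benzyl cation); the azaphilone core and the hindered C7 ester, which cannot ionise next to two carbonyls, survive.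

**Compound list**
1 | (S)-lactic acid | C[C@H](O)C(=O)O | starting material
2 | pivaldehyde | CC(C)(C)C=O | starting material
3 | (2S,5S)-2-tert-butyl-5-methyl-1,3-dioxolan-4-one | C[C@@H]1O[C@H](C(C)(C)C)OC1=O | intermediate
4 | 4-bromo-2H-pyran-2-one | O=C1C=C(Br)C=CO1 | starting material
5 | 3,3-diethoxyprop-1-yne | C#CC(OCC)OCC | starting material
6 | 4-(3,3-diethoxyprop-1-yn-1-yl)-2H-pyran-2-one | O=C1C=C(C#CC(OCC)OCC)C=CO1 | intermediate
7 | (5R)-2-(3,3-diethoxyprop-1-yn-1-yl)-4,5-dihydroxy-5-methyl-6-oxocyclohexa-1,3-diene-1-carbaldehyde | O[C@]1(C)C(O)=CC(C#CC(OCC)OCC)=C(C=O)C1=O | intermediate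
8 | (7R)-7-hydroxy-7-methyl-6,8-dioxo-7,8-dihydro-6H-isochromene-3-carbaldehyde | O[C@]1(C)C(=O)C=C2C=C(C=O)OC=C2C1=O | intermediate
9 | tert-butyl (triphenylphosphoranylidene)acetate | CC(C)(C)OC(=O)C=P(c1ccccc1)(c1ccccc1)c1ccccc1 | starting material
10 | tert-butyl (2E)-3-[(7R)-7-hydroxy-7-methyl-6,8-dioxo-7,8-dihydro-6H-isochromen-3-yl]prop-2-enoate | O[C@]1(C)C(=O)C=C2C=C(/C=C/C(=O)OC(C)(C)C)OC=C2C1=O | intermediate
11 | orsellinic acid | Cc1cc(O)cc(O)c1C(=O)O | starting material
12 | 2,4-bis[(4-methoxybenzyl)oxy]-6-methylbenzoic acid | Cc1cc(OCc2ccc(OC)cc2)cc(OCc2ccc(OC)cc2)c1C(=O)O | intermediate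
13 | (7R)-3-[(1E)-3-tert-butoxy-3-oxoprop-1-en-1-yl]-7-methyl-6,8-dioxo-7,8-dihydro-6H-isochromen-7-yl 2,4-bis[(4-methoxybenzyl)oxy]-6-methylbenzoate | Cc1cc(OCc2ccc(OC)cc2)cc(OCc2ccc(OC)cc2)c1C(=O)O[C@]1(C)C(=O)C=C2C=C(/C=C/C(=O)OC(C)(C)C)OC=C2C1=O | intermediate
14 | mitorubrinic acid, (7R) | Cc1cc(O)cc(O)c1C(=O)O[C@]1(C)C(=O)C=C2C=C(/C=C/C(=O)O)OC=C2C1=O | target

**Totals**
Total steps: 8. Longest linear sequence: 6 (Steps 2→3→4→5→7→8, or 1→3→4→5→7→8).

**Three steps most likely to fail**
1. Step 3 (proposed photo-annulation). Risks are a dark 1,6-addition of the enolate to 6, slow Dieckmann closure, and imperfect facial selectivity eroding ee. Fallback (known chemistry, thermal and stepwise):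
   - open 6 with NaOMe/MeOH–HC(OMe)3 to methyl 3-(3,3-diethoxypropynyl)-5,5-dimethoxypent-2-enoate;
   - saponify and convert to the acid chloride;
   - C-acylate the LDA enolate of 3 (classical Seebach acylation, same facial control);
   - close ring A by LiHMDS γ-deprotonation and vinylogous Dieckmann onto the dioxolanone;
   - unveil C1 with mild acid to reach 7.
2. Step 4 (cycloisomerisation and hydrolysis). Risks are 5-exo closure, base-induced α-ketol rearrangement of the 2-hydroxy-1,3-diketone, and slow acetal hydrolysis. Fallback: electrophilic 6-endo iodocyclisation (I2, NaHCO3, MeCN) to the 4-iodo-azaphilone, then Pd-catalysed formate hydrodeiodination and the same acid hydrolysis.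
3. Step 7 (doubly hindered esterification). Fallback: change the acyl donor to the orsellinate acetonide, 7-[(4-methoxybenzyl)oxy]-2,2,5-trimethyl-4H-1,3-benzodioxin-4-one, opened by the C7 alkoxide of 10 (NaHMDS, −78 °C), the transesterification known from resorcylate syntheses. This delivers the ester with the 2-OH already free.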